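**Retrosynthetic overview**
1. Target 13 (robustol) comes from its trimethyl ether 11 by global O-demethylation.
2. 11 comes from the 20-membered ene-diol 9 by one-pot alkene hydrogenation and benzylic C–O hydrogenolysis.
3. 9 comes from bis-alkenyl diol 8 by ring-closing metathesis; this is the only ring formed, both arenes are bought.
4. 8 comes from dialdehyde 4 by double Grignard addition of a C7 alkenyl unit (2 × C1 + 2 × C7 − C2H4 = the C14 bridge).
5. 4 comes from phenol 1 and ortho-bromobenzaldehyde 2 by Ullmann diaryl ether coupling.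

Assumption: the target has no stereocentre and is achiral, so no enantiocontrol is needed; the carbinol centres in 7–10 and the alkene in 9 are formed as mixtures and are all erased in step 4. Compounds 1, 2 and 5 are taken as catalogue chemicals.

**Step 1**
Reactants: 1 3-hydroxy-5-methoxybenzaldehyde; 2 2-bromo-3,5-dimethoxybenzaldehyde
Product: 4 2-(3-formyl-5-methoxyphenoxy)-3,5-dimethoxybenzaldehyde, via cesium 3-formyl-5-methoxyphenoxide 3 (not isolated)
Conditions: CuI (10 mol%), N,N-dimethylglycine·HCl (30 mol%), Cs2CO3 (2.5 equiv), 1,4-dioxane, 100 °C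
Reagents that add atoms: none
Why: Ullmann-type Cu(I)-catalysed diaryl ether coupling, in which the ortho-formyl group activates the C–Br bond of 2 towards substitution by the unhindered phenoxide 3 and both non-enolisable aldehydes tolerate carbonate; no stereocentre is formed.

**Step 2**
Reactants: 4 2-(3-formyl-5-methoxyphenoxy)-3,5-dimethoxybenzaldehyde; 5 7-bromohept-1-ene
Product: 8 1-{2-[3-(1-hydroxyoct-7-en-1-yl)-5-methoxyphenoxy]-3,5-dimethoxyphenyl}oct-7-en-1-ol (mixture of diastereomers), via hept-6-enylmagnesium bromide 6 (not isolated), via bis(bromomagnesium) dialkoxide 7 (not isolated)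
Conditions: 5 (3 equiv), Mg, cat. I2, THF, 40 °C; then 4, THF, 0 °C → rt; sat. aq NH4Cl
Reagents that add atoms: none
Why: Grignard 1,2-addition to two non-enolisable aryl aldehydes; the two carbinol centres form without control, which does not matter because both are removed in step 4.

**Step 3**
Reactants: 8 1-{2-[3-(1-hydroxyoct-7-en-1-yl)-5-methoxyphenoxy]-3,5-dimethoxyphenyl}oct-7-en-1-ol
Product: 9 1,14-dihydroxy-7,8-didehydro-tri-O-methylrobustol (20-membered ene-diol macrocycle; OH on both benzylic bridge carbons; C7=C8 alkene; E/Z plus diastereomer mixture)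
Conditions: Grubbs II (5 mol%), CH2Cl2 (2 mM), 40 °C
Reagents that add atoms: none
Why: Ring-closing olefin metathesis of two unhindered terminal alkenes at high dilution, driven by loss of ethene, closes the strain-free 20-membered ring; free alcohols are tolerated and alkene geometry is irrelevant.

**Step 4**
Reactants: 9 1,14-dihydroxy-7,8-didehydro-tri-O-methylrobustol
Product: 11 tri-O-methylrobustol (robustol with all three phenols as methyl ethers; achiral), via saturated macrocyclic 1,14-diol 10 (not isolated)
Conditions: H2 (4 bar), 10% Pd/C, AcOH–EtOAc, cat. HClO4, 50 °C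
Reagents that add atoms: none
Why: Heterogeneous catalytic hydrogenation saturates the alkene, then acid-promoted Pd-catalysed benzylic C–O hydrogenolysis removes both secondary benzylic hydroxyls as water, erasing every stereo-element while the aryl ethers stay intact.

**Step 5**
Reactants: 11 tri-O-methylrobustol
Product: 13 robustol (target), via tris(dibromoboryl) aryl ether 12 (not isolated)
Conditions: BBr3 (6 equiv), CH2Cl2, −78 °C → rt; then H2O, 0 °C
Reagents that add atoms: none
Why: BBr3 aryl methyl ether cleavage (Lewis-acid complexation, then SN2 attack of bromide on methyl) removes all three methyl groups, while the diaryl ether has no sp3 carbon to attack and survives; aqueous work-up hydrolyses the aryl borates.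

**Compound list**
1 | 3-hydroxy-5-methoxybenzaldehyde | COc1cc(O)cc(C=O)c1 | starting material
2 | 2-bromo-3,5-dimethoxybenzaldehyde | COc1cc(OC)c(Br)c(C=O)c1 | starting material
3 | cesium 3-formyl-5-methoxyphenoxide | [Cs+].[O-]c1cc(OC)cc(C=O)c1 | intermediate (not isolated)
4 | 2-(3-formyl-5-methoxyphenoxy)-3,5-dimethoxybenzaldehyde | COc1cc(Oc2c(OC)cc(OC)cc2C=O)cc(C=O)c1 | intermediate
5 | 7-bromohept-1-ene | BrCCCCCC=C | starting material
6 | hept-6-enylmagnesium bromide | Br[Mg]CCCCCC=C | intermediate (not isolated)
7 | bis(bromomagnesium) dialkoxide of diol 8 (stereo-undefined mixture) | COc1cc(Oc2c(OC)cc(OC)cc2C(O[Mg]Br)CCCCCC=C)cc(C(O[Mg]Br)CCCCCC=C)c1 | intermediate (not isolated)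
8 | 1-{2-[3-(1-hydroxyoct-7-en-1-yl)-5-methoxyphenoxy]-3,5-dimethoxyphenyl}oct-7-en-1-ol (both carbinol centres unselective, diastereomer mixture) | COc1cc(Oc2c(OC)cc(OC)cc2C(O)CCCCCC=C)cc(C(O)CCCCCC=C)c1 | intermediate
9 | 1,14-dihydroxy-7,8-didehydro-tri-O-methylrobustol (20-membered ene-diol; E/Z and diastereomer mixture) | COc1cc2cc(c1)Oc1c(OC)cc(OC)cc1C(O)CCCCCC=CCCCCCC2O | intermediate
10 | 1,14-dihydroxy-tri-O-methylrobustol (saturated macrocyclic diol, diastereomer mixture) | COc1cc2cc(c1)Oc1c(OC)cc(OC)cc1C(O)CCCCCCCCCCCCC2O | intermediate (not isolated)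
11 | tri-O-methylrobustol (achiral) | COc1cc2cc(c1)Oc1c(OC)cc(OC)cc1CCCCCCCCCCCCCC2 | intermediate
12 | tris(dibromoboryl) aryl ether of robustol | BrB(Br)Oc1cc2cc(c1)Oc1c(OB(Br)Br)cc(OB(Br)Br)cc1CCCCCCCCCCCCCC2 | intermediate (not isolated)
13 | robustol (achiral; no stereocentres) | Oc1cc2cc(c1)Oc1c(O)cc(O)cc1CCCCCCCCCCCCCC2 | target

**Totals**
Total step count: 5. Longest linear sequence: 5 steps (1 or 2 → 4 → 8 → 9 → 11 → 13).

**Three steps most likely to fail, with fallbacks**

Step 1 (Ullmann coupling at a di-ortho-substituted, electron-rich aryl bromide). If the copper-catalysed coupling stalls, replace it by an uncatalysed SNAr reaction. Setting out from 1, the phenoxide 3 is formed with Cs2CO3 in DMF at 90 °C. It is reacted with 2-fluoro-3,5-dimethoxybenzaldehyde F1, which is made by Selectfluor fluorination of 3,5-dimethoxybenzaldehyde in MeCN. The ortho-formyl group activates the fluoride for addition–elimination. The product is dialdehyde 4, where the route is rejoined.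

Step 3 (macrocyclic RCM; risk of oligomers or isomerisation and ring contraction). If metathesis fails, close the ring by a double Wittig olefination instead. Setting out from 4, dodecane-1,12-diylbis(triphenylphosphonium) dibromide F2 is prepared from 1,12-dibromododecane and PPh3 in MeCN at reflux. KHMDS (2 equiv, THF, −78 °C) converts it into the bis-ylide dodecane-1,12-diylidenebis(triphenylphosphorane) F3. Dialdehyde 4 is added to F3 by syringe pump at high dilution to give 1,2:13,14-bis-dehydro-tri-O-methylrobustol F4, a macrocyclic diene that is mainly Z,Z. Hydrogenation (H2, Pd/C, EtOAc) gives 11, where the route is rejoined; this also bypasses steps 2 and 4.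

Step 4 (double hydrogenolysis of benzylic alcohols that have no para donor). If the reaction stops at diol 10, replace C–O hydrogenolysis by elimination then hydrogenation. Setting out from 9, catalytic p-TsOH in toluene at reflux with a Dean–Stark trap dehydrates both carbinols. This gives 1,2:7,8:13,14-tris-dehydro-tri-O-methylrobustol F5, a macrocyclic triene with two styrenyl alkenes as an E/Z mixture. Hydrogenation (H2, Pd/C, EtOAc) saturates all three alkenes and gives 11, where the route is rejoined.

**Further compounds**
F1 | step 1 | 2-fluoro-3,5-dimethoxybenzaldehyde | COc1cc(OC)c(F)c(C=O)c1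
F2 | step 3 | dodecane-1,12-diylbis(triphenylphosphonium) dibromide | [Br-].[Br-].c1ccc(cc1)[P+](c1ccccc1)(c1ccccc1)CCCCCCCCCCCC[P+](c1ccccc1)(c1ccccc1)c1ccccc1
F3 | step 3 | dodecane-1,12-diylidenebis(triphenylphosphorane) | c1ccc(cc1)P(c1ccccc1)(c1ccccc1)=CCCCCCCCCCCC=P(c1ccccc1)(c1ccccc1)c1ccccc1
F4 | step 3 | 1,2:13,14-bis-dehydro-tri-O-methylrobustol (macrocyclic diene, mainly Z,Z, geometry not defined) | COc1cc2cc(c1)Oc1c(OC)cc(OC)cc1C=CCCCCCCCCCCC=C2
F5 | step 4 | 1,2:7,8:13,14-tris-dehydro-tri-O-methylrobustol (macrocyclic triene, E/Z mixture) | COc1cc2cc(c1)Oc1c(OC)cc(OC)cc1C=CCCCCC=CCCCCC=C2
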